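(The constants were drawn at random within sensible limits; what happens was integrated by code.)

In beta and in alpha, each mole of the charge is either G or Q, and each mole of J is either J or a living end. After the feed both totals stay as charged, so once J has begun its chains, the length asked for is Q over the J charged.

| flask | G | J | time | remark |
|---|---|---|---|---|
| beta | 0.30 M (fed, over 12 s) | 4.8 mol% | 4.0 min | the fed solution adds 0.10 times the starting volume |
| alpha | 0.30 M (fed, over 12 s) | 15 mol% | 4.0 min | the fed solution adds 0.10 times the starting volume |

    G + X → Q + X, rate k1*[X]*[G] (k1 = 0.65 L mol⁻¹ s⁻¹)
    Q + X → G + X, rate k2*[X] as long as [Q] is above zero (k2 = 0.033 s⁻¹)
    G + J → X + Q (k3 = 0.32 L mol⁻¹ s⁻¹)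

* which of the two ends with the longer chains by the average number of monomer units in a chain (chains begun, living or dead) ("neither" if they lie within 10%) (beta / alpha / neither)
* average number of monomer units in a chain (chains begun, living or dead) at the end, beta
* average number of monomer units in a chain (chains begun, living or dead) at the end, alpha

- amounts are per litre of the starting volume; all of the dose is in the solution fed
- the average divides the monomer in chains by the number of chains begun, living and dead together
- run time (beta): 4.0 min

Where does growth stop? Where a living end gains G as fast as it loses Q. Both rates carry the living ends, so these cancel, and the balance falls at G equal to the loss constant over the growth constant, 0.0508 M. Call this the floor of G; the field says equilibrium monomer concentration.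

How much can enter chains? The feed dilutes the charge to 0.273 M, so 81.4% of it lies above the floor. Dividing by the loading gives the ceiling length: 17.0 for beta, 5.43 for alpha.

Does the run reach that? G's distance from the floor decays pseudo-first-order, at the growth constant times the living ends. With every J begun, those ends are 0.0131 M in beta and 0.0409 M in alpha. The half-times are 1.36 min and 0.434 min, against a run of 4.0 min. Joining the early end to the late end gives 14.8 for beta and 5.42 for alpha. This is my joined length: the ceiling length times the fraction of the distance closed by the asked time.

But the ends aren't there at the start! True. At the diluted charge J has a half-life of 7.94 s and the feed lasts 12 s, together shorter than beta's half-time. So I keep the form, expecting beta's figure to run high, and say beta ends longer.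

The forecast answers neither, with lengths of 0 and 0. Its ground is a dose of 0.027 M after dilution, so that “living ends depolymerise faster than they grow at every moment of the run”. We part there: my diluted charge of 0.273 M stands above the floor.

The simulation gives beta: 14.5 for beta, 5.42 for alpha.

In beta, the half-life of G by its turning into Q is 1.4 min at the asked time, against the run of 4.0 min; G stands at 30.2% of the charge, above alpha's 18.8%, and the length lies below the joined 14.8. Alpha's length reads the same at 4.0 min as at 40.0 min.

Take a neighbour of beta, the same flask with 1.9 mol% of J: its half-time is 3.43 min and its joined length 23.7. The simulation gives this neighbour 23.1, with G at 56.2% of the charge.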